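**Retrosynthetic overview** (carotenoid locants: ring C1–C6, C7 = ring-fusion =CH, C8 = CH–O, chain from C9)
1. Target 10 comes from the C2-symmetric 3,3'-diketone 9 by two-fold equatorial hydride delivery (sets C3, C3').
2. Each 2,5-dihydrofuran (O–C5–C6=C7–C8) of 9 is cut at C7–C8 and O–C5, a formal [3+2] of a formyl group (C8=O) of the C20 dial 6 with a C5–C6=C7 unit. Enabling feature: the ether carbon C5 is β to C3, so at the 3-ketone level C5 is the β-carbon of a cyclohex-2-enone (C3=O, C4=C5) and O–C5 is an oxa-Michael bond, while C7 is an exocyclic alkenyl carbon that can carry a metal.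
3. The carbocycle is not made beforehand: C5–C6 arises by syn-carbometalation of a C6≡C7 alkyne by the C5 alkenyl metal of the open-chain (Z)-iodoenynone 5, which also places C8 cis to C5 on C6=C7.
4. Ring order in the key step, at both ends of 6 at once: cyclohexenone (6-exo-dig), then C7–C8 coupling (sets C8), then dihydrofuran (5-exo-trig, sets C5). Compound 5 comes from acid 1 and stannane 2 by acyl Stille coupling and ynone hydroiodination.

Key step: step 3

Assumption: all-E crocetindialdehyde 6 and 3,3-dimethylpent-4-ynoic acid 1 are taken as catalogue compounds (specialty suppliers); the target is read from the SMILES as (3S,5R,8R,3'S,5'R,8'R), and all polyene steps are run under argon in dim light with non-acidic work-up.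

**Step 1**
Reactants: 1 3,3-dimethylpent-4-ynoic acid; 2 tributyl(prop-1-yn-1-yl)stannane
Product: 4 6,6-dimethylocta-2,7-diyn-4-one, via 3,3-dimethylpent-4-ynoyl chloride 3 (not isolated)
Conditions: (COCl)2, DMF (cat.), CH2Cl2, 0 °C → rt, evaporate; then 2, PdCl2(PPh3)2 (2 mol %), ClCH2CH2Cl, 60 °C
Reagents that add atoms: none
Why: Acid chloride formation and acyl Stille coupling; alkynylstannanes transmetalate fastest of all stannanes, so the acyl–Pd should be intercepted before decarbonylation or insertion of the unactivated terminal alkyne, and no base or copper is present to engage the C≡C–H bond.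

**Step 2**
Reactants: 4 6,6-dimethylocta-2,7-diyn-4-one
Product: 5 (Z)-2-iodo-6,6-dimethyloct-2-en-7-yn-4-one
Conditions: NaI, AcOH, rt, dark
Reagents that add atoms: sodium iodide, [Na+].[I-]
Why: Conjugate hydroiodination of an ynone; iodide adds to the β-carbon and the allenol is protonated anti, which should give the (Z)-β-iodoenone (I cis to C=O) under kinetic control, while the isolated terminal alkyne is inert to NaI/AcOH.

**Step 3**
Reactants: 5 (Z)-2-iodo-6,6-dimethyloct-2-en-7-yn-4-one (2.4 equiv); 6 all-E crocetindialdehyde
Product: 9 (5R,8R,5'R,8'R)-5,8:5',8'-diepoxy-5,8,5',8'-tetrahydro-β,β-carotene-3,3'-dione, via cyclised (Z)-alkenylchromium(III) species 7 (not isolated), via bis-(Z)-hydroxy dienone 8 (not isolated)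
Conditions: CrCl2 (20 mol %), chiral oxazoline–sulfonamide ligand (22 mol %, enantiomer chosen for Re-face addition), proton sponge (22 mol %), NiCl2·2,9-dimethyl-1,10-phenanthroline (4 mol %), Mn, Cp2ZrCl2, LiCl, MeCN–THF, rt, Ar, dark; then aq. NaHCO3, DBU (10 mol %), THF, 0 °C
Reagents that add atoms: none
Why: Proposed new method: Ni(0) inserts into the C–I bond of 5, the alkenyl–Ni closes the cyclohexenone by 6-exo-dig syn-carbonickelation of the tethered C6≡C7 alkyne (gem-dimethyl effect), Ni→Cr transmetalation gives the chiral alkenyl–Cr(III) 7, which adds 1,2 to each formyl group of 6, and the C8 alkoxide then closes the 2,5-dihydrofuran by 5-exo-trig oxa-Michael addition to C5 (β-carbon of the C3=O/C4=C5 enone); the closest known reaction types are Ni-catalysed carbometalative cyclisation of alkyne-tethered alkenyl halides, the catalytic asymmetric Nozaki–Hiyama–Kishi alkenylation of enals, and Ni/Cr coupling followed by oxy-Michael ring closure, which have not been merged on this substrate class. C8 and C8' are set by the chiral sulfonamide–Cr(III) complex (Re-face delivery gives 8R,8'R); the two termini react independently, so mismatched events end in a separable meso diastereomer. C5 and C5' are relayed from C8: syn-insertion forces C8 cis to C5 on C6=C7, and in the oxa-Michael transition state allylic 1,3-strain with the in-plane C5 methyl turns C8–H inward and the polyene outward, so oxygen adds to the face that leaves the C5 methyl trans to the chain (5R with 8R). The step needs cyclisation before carbonyl addition (intramolecular insertion at Ni against bimolecular transmetalation and addition), retention of the strained Z alkenyl metal (immediate capture), 1,2- and not conjugate addition to the polyenal (normal for alkenyl–Cr(III)), and kinetic rather than equilibrating ring closure (catalytic base, 0 °C, short time).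

**Step 4**
Reactants: 9 (5R,8R,5'R,8'R)-5,8:5',8'-diepoxy-5,8,5',8'-tetrahydro-β,β-carotene-3,3'-dione
Product: 10 (3S,5R,8R,3'S,5'R,8'R)-5,8:5',8'-diepoxy-5,8,5',8'-tetrahydro-β,β-carotene-3,3'-diol (CNP0281603.1)
Conditions: L-Selectride (2.5 equiv), THF, −78 °C; then H2O, non-oxidative work-up
Reagents that add atoms: none
Why: Substrate-controlled reduction with a bulky trialkylborohydride; the planar dihydrofuran holds C5–O in the C6=C7 plane, so the C5 methyl is axial and with the axial C1 methyl blocks the axial trajectory at C3, and equatorial hydride entry should give the axial 3-OH cis to the C5 methyl (3S,3'S), as in 3,3,5-trimethylcyclohexanone reductions.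

**Compound list**
1 | 3,3-dimethylpent-4-ynoic acid | C#CC(C)(C)CC(=O)O | starting material
2 | tributyl(prop-1-yn-1-yl)stannane | CC#C[Sn](CCCC)(CCCC)CCCC | starting material
3 | 3,3-dimethylpent-4-ynoyl chloride | C#CC(C)(C)CC(=O)Cl | intermediate
4 | 6,6-dimethylocta-2,7-diyn-4-one | CC#CC(=O)CC(C)(C)C#C | intermediate
5 | (Z)-2-iodo-6,6-dimethyloct-2-en-7-yn-4-one | C/C(I)=C/C(=O)CC(C)(C)C#C | intermediate
6 | all-E crocetindialdehyde, (2E,4E,6E,8E,10E,12E,14E)-2,6,11,15-tetramethylhexadeca-2,4,6,8,10,12,14-heptaenedial | CC(/C=C/C=C(\C)C=O)=C\C=C\C=C(C)\C=C\C=C(/C)C=O | starting material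
7 | (Z)-[(2,6,6-trimethyl-4-oxocyclohex-2-en-1-ylidene)methyl]chromium(III) species, drawn as the dichloride with the chiral ligand omitted | Cl[Cr](Cl)/C=C1\C(C)=CC(=O)CC1(C)C | intermediate
8 | bis-(Z)-hydroxy dienone: all-E C20 chain of 6 in which each former CHO is an (R)-CH(OH) bound to the exocyclic (Z)-methylidene carbon of a 3,5,5-trimethylcyclohex-2-en-1-one (8R,8'R) | CC(/C=C/C=C(\C)[C@H](O)/C=C1\C(C)=CC(=O)CC1(C)C)=C\C=C\C=C(C)\C=C\C=C(/C)[C@H](O)/C=C1\C(C)=CC(=O)CC1(C)C | intermediate
9 | (5R,8R,5'R,8'R)-5,8:5',8'-diepoxy-5,8,5',8'-tetrahydro-β,β-carotene-3,3'-dione | CC(/C=C/C=C(\C)[C@H]1C=C2C(C)(C)CC(=O)C[C@@]2(C)O1)=C\C=C\C=C(C)\C=C\C=C(/C)[C@H]1C=C2C(C)(C)CC(=O)C[C@@]2(C)O1 | intermediate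
10 | (3S,5R,8R,3'S,5'R,8'R)-5,8:5',8'-diepoxy-5,8,5',8'-tetrahydro-β,β-carotene-3,3'-diol, (8R,8'R)-auroxanthin | CC(/C=C/C=C(\C)[C@H]1C=C2C(C)(C)C[C@H](O)C[C@@]2(C)O1)=C\C=C\C=C(C)\C=C\C=C(/C)[C@H]1C=C2C(C)(C)C[C@H](O)C[C@@]2(C)O1 | target

**Step count and risks**
Total step count: 4. Longest linear sequence: 4 (1 → 4 → 5 → 9 → 10).

Steps most likely to fail:

Step 3 (proposed new method). Four processes may go wrong. The uncyclised alkenyl metal may transmetalate and add to the aldehyde before alkyne insertion. The strained Z alkenyl nickel may isomerise to E, after which ring closure is impossible. Reversible oxa-Michael addition may erode the C5 relay. The low-valent metals may reduce or pinacol-couple the polyenal. The fallback uses known chemistry, sets out from 5 and comes back at 9. Compound 5 is first cyclised on its own by Pd(PPh3)4-catalysed 6-exo-dig carbopalladation with stannyl capture (Me3SnSnMe3, toluene, 80 °C) to (Z)-3,5,5-trimethyl-4-[(trimethylstannyl)methylidene]cyclohex-2-en-1-one F1. Iododestannylation with retention (I2, CH2Cl2, 0 °C) then gives (Z)-4-(iodomethylidene)-3,5,5-trimethylcyclohex-2-en-1-one F2. Isolated F2 enters a conventional catalytic asymmetric Nozaki–Hiyama–Kishi alkenylation with 6 under the same chiral Cr catalyst, and the diol 8 so formed is closed by the same catalytic-base oxa-Michael step to 9.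

Step 4. The basic hydride may enolise the ketone and trigger β-elimination of the C5–O bond (retro-oxa-Michael), or facial selectivity may be insufficient if the ring leaves the chair assumed. The fallback sets out from 9 and comes back at 10. It replaces substrate control by reagent control with a Lewis-acid-activated, non-basic hydride transfer: Corey–Bakshi–Shibata reduction with 2-methyl-oxazaborolidine (enantiomer chosen to reinforce equatorial delivery) and catecholborane in toluene at −78 °C, where the polyene should not be hydroborated. No new compound arises (F0).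

Step 1. The acyl–palladium intermediate may decarbonylate or insert the tethered terminal alkyne before transmetalation, and tin residues may be carried forward. The fallback sets out from 1 and comes back at 4. Amide coupling (EDC·HCl, MeNHOMe·HCl, iPr2NEt, CH2Cl2) gives N-methoxy-N,3,3-trimethylpent-4-ynamide F3. Treatment with 1-propynylmagnesium bromide (3 equiv, THF, −20 °C) then gives 4; the excess covers deprotonation of the terminal alkyne and the chelated tetrahedral intermediate should prevent over-addition.

**Further compounds**
F1 | step 3 | (Z)-3,5,5-trimethyl-4-[(trimethylstannyl)methylidene]cyclohex-2-en-1-one | C[Sn](C)(C)/C=C1\C(C)=CC(=O)CC1(C)C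
F2 | step 3 | (Z)-4-(iodomethylidene)-3,5,5-trimethylcyclohex-2-en-1-one | I/C=C1\C(C)=CC(=O)CC1(C)C
F0 | step 4 | none | none
F3 | step 1 | N-methoxy-N,3,3-trimethylpent-4-ynamide | C#CC(C)(C)CC(=O)N(C)OC
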